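**Retrosynthetic overview**

1. The strategy rests on the C3–C4 bond of the only ring, the furan-2(5H)-one (O1, C2–C5). C3 carries the (R)-1-acetoxybutyl chain and C4–Br is at the carboxylic acid oxidation level, so C4–Br ⇐ C4–OH of a tetronic acid.
2. Late stage: C5=CBr2 ⇐ C5=CHBr ⇐ C5=CH2 ⇐ C5(H)–CH3 by three bromination/dehydrobromination rounds. C1′–OAc ⇐ C1′–OSiMe2tBu, exchanged before any radical chemistry.
3. Key disconnection C3–C4: Dieckmann closure of the O-[(R)-3-silyloxyhexanoyl] ester of methyl lactate, the only ring-forming step.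
4. The single stereocentre C1′ comes from RuCl2[(R)-BINAP]-catalysed hydrogenation of methyl 3-oxohexanoate.

Key step: step 5

Remark: the carbon that becomes C5 comes from racemic methyl lactate and is carried as both epimers, because it becomes sp2 in step 9. Compounds 6–13 are single enantiomers at C1′ and epimer mixtures at that carbon only; their SMILES leave it undefined, as do those of the transient C5 centres in 15 and 17.

**Route**

Step 1
Reactants: 1 methyl 3-oxohexanoate
Product: 2 methyl (R)-3-hydroxyhexanoate
Conditions: RuCl2[(R)-BINAP] (0.1 mol %; BINAP = 2,2′-bis(diphenylphosphino)-1,1′-binaphthyl), H2 (50 atm), MeOH, 50 °C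
Reagents that add atoms: none
Why: Noyori asymmetric hydrogenation of a β-keto ester; the (R)-BINAP ligand on the ester-chelated ruthenium hydride directs hydrogen to the ketone face that gives the (R)-carbinol, as it does for the lower homologues.

Step 2
Reactants: 2 methyl (R)-3-hydroxyhexanoate
Product: 3 methyl (R)-3-(tert-butyldimethylsilyloxy)hexanoate
Conditions: TBSCl, imidazole, DMF, rt
Reagents that add atoms: tert-butyldimethylsilyl chloride, CC(C)(C)[Si](C)(C)Cl
Why: Imidazole-promoted O-silylation of a secondary alcohol; the C–O bond is not broken, so the configuration is retained.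

Step 3
Reactants: 3 methyl (R)-3-(tert-butyldimethylsilyloxy)hexanoate
Product: 4 (R)-3-(tert-butyldimethylsilyloxy)hexanoic acid
Conditions: LiOH·H2O, THF/MeOH/H2O, 0 °C → rt; then 1 M HCl to pH 3–4, 0 °C
Reagents that add atoms: lithium hydroxide, [Li+].[OH-]
Why: Saponification of the methyl ester; hydroxide adds to the ester carbonyl faster than it triggers β-elimination of the silyl ether, and the brief cold acidification leaves the silyl ether in place.

Step 4
Reactants: 4 (R)-3-(tert-butyldimethylsilyloxy)hexanoic acid; 5 methyl lactate (racemic)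
Product: 6 methyl 2-{[(R)-3-(tert-butyldimethylsilyloxy)hexanoyl]oxy}propanoate (both epimers at the lactate carbon)
Conditions: DCC, DMAP (cat.), CH2Cl2, 0 °C → rt
Reagents that add atoms: none
Why: Steglich esterification; the acylpyridinium formed from the DCC-activated acid acylates the secondary hydroxyl of methyl lactate under neutral conditions that do not affect the silyl ether or the stereocentre.

Step 5
Reactants: 6 methyl 2-{[(R)-3-(tert-butyldimethylsilyloxy)hexanoyl]oxy}propanoate
Product: 9 3-[(R)-1-(tert-butyldimethylsilyloxy)butyl]-4-hydroxy-5-methylfuran-2(5H)-one, via lithium ester enolate 7 (not isolated), via lithium tetronate 8 (not isolated)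
Conditions: LiN(SiMe3)2 (2.3 equiv), THF, −78 °C (6 added slowly to the base), then → −20 °C; cold 1 M HCl to pH 2–3
Reagents that add atoms: none
Why: LiN(SiMe3)2 removes an α-hydrogen of the hexanoyl ester to give enolate 7, whose α-carbon adds to the neighbouring lactate methyl ester carbonyl; loss of methoxide from the tetrahedral intermediate forms the C3–C4 bond, and the resulting β-keto lactone is deprotonated at once to the tetronate 8 (a vinylogous carboxylate, pKa of the acid about 4), which makes the sequence irreversible. This is the Dieckmann (intramolecular Claisen) condensation of α-acyloxy esters, the standard entry to 3-alkyl tetronic acids. The one ring closes as a 5-exo-trig attack on the ester carbonyl with the enolate C=C inside the new ring (enolendo), a geometry less favourable than an enolexo closure but the established one for tetronic and tetramic acids. No stereocentre is created: C1′ was set in step 1 and is not at a reacting atom, and C5 is an epimer mixture that is erased in step 9. The step needs C-acylation to beat β-elimination of the silyloxy group from 7 and acyl migration from the lactate-side enolate (Chan rearrangement); the low temperature, the poor leaving ability of a silanolate, and the reversible enolisation by the weak amide base, with only the Dieckmann path ending irreversibly in 8, should secure this.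

Step 6
Reactants: 9 3-[(R)-1-(tert-butyldimethylsilyloxy)butyl]-4-hydroxy-5-methylfuran-2(5H)-one
Product: 10 4-bromo-3-[(R)-1-(tert-butyldimethylsilyloxy)butyl]-5-methylfuran-2(5H)-one
Conditions: (COBr)2 (1.2 equiv), DMF (1.3 equiv), CH2Cl2, 0 °C, 20 min; then 9, 0 °C → rt
Reagents that add atoms: oxalyl bromide, O=C(Br)C(Br)=O
Why: Vilsmeier-type deoxybromination of a vinylogous acid (O-formiminium activation of C4–OH, then bromide addition–elimination at C4), the standard conversion of tetronic acids into 4-bromofuranones; C1′ is not involved.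

Step 7
Reactants: 10 4-bromo-3-[(R)-1-(tert-butyldimethylsilyloxy)butyl]-5-methylfuran-2(5H)-one
Product: 11 4-bromo-3-[(R)-1-hydroxybutyl]-5-methylfuran-2(5H)-one
Conditions: HF (48 % aq.), MeCN, 0 °C → rt
Reagents that add atoms: none
Why: Acidic fluoride desilylation driven by Si–F bond formation; only the Si–O bond is cleaved, so C1′ keeps its configuration, and no base is present that could deprotonate C5–H or displace the C4 bromide.

Step 8
Reactants: 11 4-bromo-3-[(R)-1-hydroxybutyl]-5-methylfuran-2(5H)-one
Product: 12 3-[(R)-1-acetoxybutyl]-4-bromo-5-methylfuran-2(5H)-one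
Conditions: Ac2O (1.5 equiv), Sc(OTf)3 (1 mol %), MeCN, 0 °C
Reagents that add atoms: acetic anhydride, CC(=O)OC(C)=O
Why: Lewis-acid-catalysed O-acetylation of a secondary alcohol with retention at C1′; the final ester is installed here because an acetoxy-bearing C–H is a poorer hydrogen donor to bromine atoms than a silyloxy-bearing one, and because the finished tribromide would not tolerate fluoride or nucleophilic acylation catalysts.

Step 9
Reactants: 12 3-[(R)-1-acetoxybutyl]-4-bromo-5-methylfuran-2(5H)-one
Product: 14 3-[(R)-1-acetoxybutyl]-4-bromo-5-methylenefuran-2(5H)-one, via 5-bromo lactone 13 (not isolated)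
Conditions: NBS (1.05 equiv), AIBN (5 mol %), PhCF3, 85 °C; cool, filter; then DBU (1.1 equiv), CH2Cl2, 0 °C
Reagents that add atoms: none
Why: Wohl–Ziegler bromination at C5, whose hydrogen is tertiary and gives a radical delocalised over O1–C5–C4–C3 (a 2-oxyfuranyl radical), as in the standard C5 bromination of 3-methylfuran-2(5H)-one where the C3 substituent is left alone; the tertiary bromide 13 then loses HBr by E2 toward the methyl group, the only source of β-hydrogens.

Step 10
Reactants: 14 3-[(R)-1-acetoxybutyl]-4-bromo-5-methylenefuran-2(5H)-one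
Product: 16 3-[(R)-1-acetoxybutyl]-4-bromo-5-[(Z)-bromomethylene]furan-2(5H)-one, via tribromide 15 (not isolated)
Conditions: Br2 (1.05 equiv), CH2Cl2, 0 °C, dark; then DBU (1.1 equiv), 0 °C
Reagents that add atoms: bromine, BrBr
Why: Electrophilic addition of bromine to the exocyclic enol-lactone alkene, the only electron-rich C=C (C3=C4 is tetrasubstituted, brominated and conjugated to the carbonyl), then E2 dehydrobromination across C5–CH2Br, expected to give mainly the Z isomer; the geometry is of no consequence because it is lost in step 11.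

Step 11
Reactants: 16 3-[(R)-1-acetoxybutyl]-4-bromo-5-[(Z)-bromomethylene]furan-2(5H)-one
Product: 18 3-[(R)-1-acetoxybutyl]-4-bromo-5-(dibromomethylene)furan-2(5H)-one (target), via tetrabromide 17 (not isolated)
Conditions: Br2 (1.2 equiv), CH2Cl2, rt, dark; then DBU (1.1 equiv), 0 °C
Reagents that add atoms: bromine, BrBr
Why: A second bromine addition to the bromomethylene alkene followed by E2 loss of HBr, for which the CHBr2 hydrogen is the only one available, gives the dibromomethylene group; the C1′ acetate and C4–Br are not affected.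

**Compound list**

1 | methyl 3-oxohexanoate | CCCC(=O)CC(=O)OC | starting material
2 | methyl (R)-3-hydroxyhexanoate | CCC[C@@H](O)CC(=O)OC | intermediate
3 | methyl (R)-3-(tert-butyldimethylsilyloxy)hexanoate | CCC[C@@H](O[Si](C)(C)C(C)(C)C)CC(=O)OC | intermediate
4 | (R)-3-(tert-butyldimethylsilyloxy)hexanoic acid | CCC[C@@H](O[Si](C)(C)C(C)(C)C)CC(=O)O | intermediate
5 | methyl lactate (racemic) | CC(O)C(=O)OC | starting material
6 | methyl 2-{[(R)-3-(tert-butyldimethylsilyloxy)hexanoyl]oxy}propanoate | CCC[C@@H](O[Si](C)(C)C(C)(C)C)CC(=O)OC(C)C(=O)OC | intermediate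
7 | lithium ester enolate of 6 (hexanoyl α-carbon) | CCC[C@@H](O[Si](C)(C)C(C)(C)C)C=C([O-])OC(C)C(=O)OC.[Li+] | intermediate (not isolated)
8 | lithium salt of 9 (lithium tetronate) | CCC[C@@H](O[Si](C)(C)C(C)(C)C)C1=C([O-])C(C)OC1=O.[Li+] | intermediate (not isolated)
9 | 3-[(R)-1-(tert-butyldimethylsilyloxy)butyl]-4-hydroxy-5-methylfuran-2(5H)-one | CCC[C@@H](O[Si](C)(C)C(C)(C)C)C1=C(O)C(C)OC1=O | intermediate
10 | 4-bromo-3-[(R)-1-(tert-butyldimethylsilyloxy)butyl]-5-methylfuran-2(5H)-one | CCC[C@@H](O[Si](C)(C)C(C)(C)C)C1=C(Br)C(C)OC1=O | intermediate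
11 | 4-bromo-3-[(R)-1-hydroxybutyl]-5-methylfuran-2(5H)-one | CCC[C@@H](O)C1=C(Br)C(C)OC1=O | intermediate
12 | 3-[(R)-1-acetoxybutyl]-4-bromo-5-methylfuran-2(5H)-one | CCC[C@@H](OC(C)=O)C1=C(Br)C(C)OC1=O | intermediate
13 | 3-[(R)-1-acetoxybutyl]-4,5-dibromo-5-methylfuran-2(5H)-one | CCC[C@@H](OC(C)=O)C1=C(Br)C(C)(Br)OC1=O | intermediate (not isolated)
14 | 3-[(R)-1-acetoxybutyl]-4-bromo-5-methylenefuran-2(5H)-one | CCC[C@@H](OC(C)=O)C1=C(Br)C(=C)OC1=O | intermediate
15 | 3-[(R)-1-acetoxybutyl]-4,5-dibromo-5-(bromomethyl)furan-2(5H)-one | CCC[C@@H](OC(C)=O)C1=C(Br)C(Br)(CBr)OC1=O | intermediate (not isolated)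
16 | 3-[(R)-1-acetoxybutyl]-4-bromo-5-[(Z)-bromomethylene]furan-2(5H)-one | CCC[C@@H](OC(C)=O)C1=C(Br)/C(=C/Br)OC1=O | intermediate
17 | 3-[(R)-1-acetoxybutyl]-4,5-dibromo-5-(dibromomethyl)furan-2(5H)-one | CCC[C@@H](OC(C)=O)C1=C(Br)C(Br)(C(Br)Br)OC1=O | intermediate (not isolated)
18 | 3-[(R)-1-acetoxybutyl]-4-bromo-5-(dibromomethylene)furan-2(5H)-one | CCC[C@@H](OC(C)=O)C1=C(Br)C(=C(Br)Br)OC1=O | target

**Totals**

Total steps: 11. Longest linear sequence: 11 steps (1 → 18).

**Steps most likely to fail**

Step 5 (key step). The risk is that β-elimination of the silanolate from enolate 7, or acyl migration from the lactate-side enolate, outruns the less favourable enolendo ring closure, so that material is lost before the tetronate forms. Fallback, from 6 back to 9: the silyl group is removed (HF, MeCN) to give methyl 2-{[(R)-3-hydroxyhexanoyl]oxy}propanoate F1. LiN(iPr)2 (3.3 equiv) in THF at −78 → −30 °C should give the dilithium alkoxide enolate F2, in which the β-oxygen is an alkoxide and cannot leave. F2 should close to the dilithium alkoxide tetronate F3. Silylation of both oxygens in the same flask with tBuMe2SiOTf should give 4-(tert-butyldimethylsilyloxy)-3-[(R)-1-(tert-butyldimethylsilyloxy)butyl]-5-methylfuran-2(5H)-one F4. Its labile enol silyl ether is then hydrolysed with aqueous citric acid in THF, which returns to 9.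

Step 9. The risk is that hydrogen abstraction at C1′ competes with abstraction at C5, which would brominate or racemise the stereocentre, or that bromination goes beyond one bromine. Fallback, from 10 back to 14, by ionic bromination before the protecting-group exchange: tBuMe2SiOTf and iPr2NEt in CH2Cl2 (−78 → 0 °C) should give the silyloxyfuran 3-bromo-5-(tert-butyldimethylsilyloxy)-4-[(R)-1-(tert-butyldimethylsilyloxy)butyl]-2-methylfuran F5. NBS in THF at −78 °C should brominate its C5, the γ-carbon of the silyl dienolate, to give 4,5-dibromo-3-[(R)-1-(tert-butyldimethylsilyloxy)butyl]-5-methylfuran-2(5H)-one F6. DBU then gives 4-bromo-3-[(R)-1-(tert-butyldimethylsilyloxy)butyl]-5-methylenefuran-2(5H)-one F7, and HF in MeCN gives 4-bromo-3-[(R)-1-hydroxybutyl]-5-methylenefuran-2(5H)-one F8. Acetylation (Ac2O, cat. Sc(OTf)3) returns to 14.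

Step 6. The risk is that HBr and the bromoiminium salt cleave the silyl ether, or ionise the C1′–O bond with help from the C4 enol, leading to loss of the protecting group, substitution at C1′ or 3-alkylidene formation, and so to erosion of configuration. Fallback, from 9 back to 10, without Brønsted acid: Tf2O and iPr2NEt in CH2Cl2 at −78 °C should give 3-[(R)-1-(tert-butyldimethylsilyloxy)butyl]-5-methyl-2-oxo-2,5-dihydrofuran-4-yl trifluoromethanesulfonate F9. Bromide addition–elimination at C4 of this vinylogous acyl triflate (LiBr, acetone, rt → 40 °C) returns to 10.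

**Further compounds**

F1 | step 5 | methyl 2-{[(R)-3-hydroxyhexanoyl]oxy}propanoate | CCC[C@@H](O)CC(=O)OC(C)C(=O)OC
F2 | step 5 | dilithium alkoxide enolate of F1 | CCC[C@@H]([O-])C=C([O-])OC(C)C(=O)OC.[Li+].[Li+]
F3 | step 5 | dilithium salt of 4-hydroxy-3-[(R)-1-hydroxybutyl]-5-methylfuran-2(5H)-one | CCC[C@@H]([O-])C1=C([O-])C(C)OC1=O.[Li+].[Li+]
F4 | step 5 | 4-(tert-butyldimethylsilyloxy)-3-[(R)-1-(tert-butyldimethylsilyloxy)butyl]-5-methylfuran-2(5H)-one | CCC[C@@H](O[Si](C)(C)C(C)(C)C)C1=C(O[Si](C)(C)C(C)(C)C)C(C)OC1=O
F5 | step 9 | 3-bromo-5-(tert-butyldimethylsilyloxy)-4-[(R)-1-(tert-butyldimethylsilyloxy)butyl]-2-methylfuran | CCC[C@@H](O[Si](C)(C)C(C)(C)C)c1c(Br)c(C)oc1O[Si](C)(C)C(C)(C)C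
F6 | step 9 | 4,5-dibromo-3-[(R)-1-(tert-butyldimethylsilyloxy)butyl]-5-methylfuran-2(5H)-one | CCC[C@@H](O[Si](C)(C)C(C)(C)C)C1=C(Br)C(C)(Br)OC1=O
F7 | step 9 | 4-bromo-3-[(R)-1-(tert-butyldimethylsilyloxy)butyl]-5-methylenefuran-2(5H)-one | CCC[C@@H](O[Si](C)(C)C(C)(C)C)C1=C(Br)C(=C)OC1=O
F8 | step 9 | 4-bromo-3-[(R)-1-hydroxybutyl]-5-methylenefuran-2(5H)-one | CCC[C@@H](O)C1=C(Br)C(=C)OC1=O
F9 | step 6 | 3-[(R)-1-(tert-butyldimethylsilyloxy)butyl]-5-methyl-2-oxo-2,5-dihydrofuran-4-yl trifluoromethanesulfonate | CCC[C@@H](O[Si](C)(C)C(C)(C)C)C1=C(OS(=O)(=O)C(F)(F)F)C(C)OC1=O
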